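**Retrosynthetic overview**
1. Feature: in ring A (C1 carbinol carbon, C2 the CH with the two-carbon linker, C3 CMe2, C4 CHBr) the quaternary C3 lies between C4 and C2, and C2 is α to C1. Removing the C1 methyl (last step, MeCeCl2) leaves a 2-alkyl-4-bromo-3,3-dimethylcyclohexanone.
2. Key disconnection, C2–C3 of ring A: the enol carbon of an open-chain ketone is joined to the CMe2 carbon of a bromonium ion. The ion is regenerated with its configuration from an (R)-bromohydrin by ionising the tertiary oxygen; an electrophilic bromine source would brominate the enol instead.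
3. The keto bromohydrin comes from a keto epoxide by bromide opening with inversion. The keto epoxide comes from a ring B propyl sulfone anion and an (S)-epoxy Weinreb amide (bond between linker carbon and carbonyl), followed by desulfonylation.
4. Ring order: ring B (oxane) first, by bromoetherification of a hydroxy sulfone cut down from (3S,6E)-nerolidol; ring A second, in the key step.

Key step: step 13

Assumption: (3S,6E)-nerolidol is bought as the single natural enantiomer, and the L-fructose-derived enantiomer of the Shi ketone (made from L-sorbose) is at hand as a catalyst.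
Locants: ring A as in line 1; ring B = oxane O1, C2 (CH3 and side chain), C3 (CHBr), C6 (CH3 and vinyl).

**Step 1**
Reactants: 1 (3S,6E)-nerolidol
Product: 2 (3S,6E)-10-bromo-3,7,11-trimethyldodeca-1,6-diene-3,11-diol (both C10 epimers)
Conditions: NBS (1.05 equiv), THF–H2O, 0 °C
Reagents that add atoms: N-bromosuccinimide, O=C1CCC(=O)N1Br; water, O
Why: Bromohydrin formation with NBS in a water-rich solvent is known to pick the terminal trisubstituted alkene of farnesyl-type chains, with water opening the bromonium ion at the tertiary carbon (Markovnikov); the CHBr centre forms as a mixture, which does not matter because this carbon becomes the aldehyde carbon in step 3.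

**Step 2**
Reactants: 2 terminal bromohydrin
Product: 3 (3S,6E)-10,11-epoxy-3,7,11-trimethyldodeca-1,6-dien-3-ol (both C10 epimers)
Conditions: K2CO3, MeOH, 23 °C
Reagents that add atoms: none
Why: Base-induced closure of a bromohydrin (intramolecular Williamson reaction) gives the epoxide under conditions that leave the tertiary allylic alcohol and both alkenes alone.

**Step 3**
Reactants: 3 terminal epoxide
Product: 5 (4E,8S)-8-hydroxy-4,8-dimethyldeca-4,9-dienal, via triol 4 (not isolated)
Conditions: H5IO6, THF–H2O, 0 °C
Reagents that add atoms: none
Why: Periodic acid hydrolyses the epoxide to the glycol 4 and then cleaves it (Malaprade glycol cleavage), which removes the three terminal carbons as acetone without touching the other two alkenes, something ozonolysis could not do.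

**Step 4**
Reactants: 5 hydroxy aldehyde
Product: 6 (4E,8S)-4,8-dimethyldeca-4,9-diene-1,8-diol
Conditions: NaBH4, MeOH, 0 °C
Reagents that add atoms: none
Why: Borohydride reduction of the aldehyde is chemoselective and creates no stereocentre.

**Step 5**
Reactants: 6 diol
Product: 7 (3S,6E)-10-iodo-3,7-dimethyldeca-1,6-dien-3-ol
Conditions: I2, PPh3, imidazole, CH2Cl2, 0 °C
Reagents that add atoms: iodine, II
Why: Appel-type iodination activates and displaces (SN2) only the unhindered primary alcohol, so the tertiary allylic alcohol stays free.

**Step 6**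
Reactants: 7 iodide
Product: 8 (3S,6E)-3,7-dimethyl-10-(phenylsulfonyl)deca-1,6-dien-3-ol
Conditions: PhSO2Na, DMF, 23 °C
Reagents that add atoms: sodium benzenesulfinate, [Na+].[O-]S(=O)c1ccccc1
Why: S-alkylation of the soft sulfinate anion by a primary iodide (SN2) gives the sulfone, which is inert to bromine electrophiles (a free primary alcohol would compete in step 7) and later acidifies the linker CH2.

**Step 7**
Reactants: 8 hydroxy sulfone
Product: 9 (2S,3R,6S)-3-bromo-6-ethenyl-2,6-dimethyl-2-[3-(phenylsulfonyl)propyl]oxane (ring B sulfone)
Conditions: NBS, (CF3)2CHOH, 4 Å MS, 0 °C, dark; chromatography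
Reagents that add atoms: N-bromosuccinimide, O=C1CCC(=O)N1Br
Why: In this bromoetherification the bromonium ion forms on the only trisubstituted alkene and the tertiary hydroxyl opens it anti at the more substituted carbon (6-endo, Markovnikov, favoured by the ionising solvent), so the E-alkene fixes bromine trans to the side chain; the C6 centre distinguishes the two alkene faces only weakly (methyl against vinyl), so both ring B diastereomers are expected in similar amounts and the (2S,3R,6S) isomer is taken on after separation.

**Step 8**
Reactants: 10 5-methylhex-4-enoic acid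
Product: 12 N-methoxy-N,5-dimethylhex-4-enamide, via acyl imidazole 11 (not isolated)
Conditions: CDI, CH2Cl2, 23 °C; then MeNH(OMe)·HCl
Reagents that add atoms: N,O-dimethylhydroxylamine hydrochloride, CNOC.Cl
Why: Amide coupling through the acyl imidazole 11 gives the Weinreb amide, chosen over a methyl ester because its carbanion adduct does not collapse before the quench, so no second equivalent of base is needed that could enolise the epoxy ester and close a cyclopropane.

**Step 9**
Reactants: 12 Weinreb amide
Product: 13 3-[(2S)-3,3-dimethyloxiran-2-yl]-N-methoxy-N-methylpropanamide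
Conditions: L-fructose-derived Shi ketone (30 mol %), Oxone (2KHSO5·KHSO4·K2SO4), K2CO3, Bu4NHSO4 (cat.), MeCN–CH2(OMe)2, aq. Na2B4O7 buffer, 0 °C
Reagents that add atoms: potassium peroxymonosulfate KHSO5, [K+].[O-]S(=O)(=O)OO
Why: In the Shi epoxidation the chiral dioxirane meets the trisubstituted alkene in the spiro transition state, and since the D-fructose-derived ketone gives the R epoxide with this alkene class, its enantiomer should give the S epoxide, the single reagent-controlled centre that becomes C4 of ring A.

**Step 10**
Reactants: 9 ring B sulfone; 13 (S)-epoxy Weinreb amide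
Product: 16 6-[(2S,3R,6S)-3-bromo-6-ethenyl-2,6-dimethyloxan-2-yl]-1-[(2S)-3,3-dimethyloxiran-2-yl]-4-(phenylsulfonyl)hexan-3-one (both C4 epimers), via lithiated sulfone 14 (not isolated), via tetrahedral adduct 15 (not isolated)
Conditions: LiN(iPr)2 (1.05 equiv), THF, −78 °C; then 13, −78 to −40 °C; AcOH
Reagents that add atoms: none
Why: In this acylation of an α-sulfonyl carbanion by a Weinreb amide, the base removes only the proton next to sulfur at −78 °C (the equatorial, neopentyl-type bromide has no antiperiplanar hydrogen and is not displaced), the hindered epoxide is not attacked, and the chelated adduct 15 holds until the acid quench so that the acidic product cannot quench 14; the sulfone-bearing centre is a mixture and disappears in step 11.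

**Step 11**
Reactants: 16 β-keto sulfone
Product: 17 6-[(2S,3R,6S)-3-bromo-6-ethenyl-2,6-dimethyloxan-2-yl]-1-[(2S)-3,3-dimethyloxiran-2-yl]hexan-3-one (keto epoxide)
Conditions: SmI2 (2.5 equiv), THF–MeOH, −78 °C
Reagents that add atoms: none
Why: Reductive desulfonylation of a β-keto sulfone by SmI2 is fast at −78 °C because the C–S bond is α to the carbonyl, whereas the unactivated secondary bromide, the epoxide, the ketone and the vinyl group are not reduced without HMPA at this temperature.

**Step 12**
Reactants: 17 keto epoxide
Product: 18 (7R)-7-bromo-1-[(2S,3R,6S)-3-bromo-6-ethenyl-2,6-dimethyloxan-2-yl]-8-hydroxy-8-methylnonan-4-one (keto bromohydrin, open form of its six-membered lactol)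
Conditions: Li2NiBr4, THF, 0 °C; then H2O (pH 7 buffer)
Reagents that add atoms: dilithium tetrabromonickelate Li2NiBr4, [Li+].[Li+].[Ni+2].[Br-].[Br-].[Br-].[Br-]
Why: Epoxide opening by the soft bromide of Li2NiBr4 is an SN2 attack at the less substituted carbon, so inversion turns the (S)-C–O centre into the (R)-C–Br centre and frees the tertiary alcohol.

**Step 13**
Reactants: 18 keto bromohydrin
Product: 21 (2R,4R)-4-bromo-2-{2-[(2S,3R,6S)-3-bromo-6-ethenyl-2,6-dimethyloxan-2-yl]ethyl}-3,3-dimethylcyclohexan-1-one (ring A bromoketone), via trifluoroacetate 19 (not isolated), via bromonium enol 20 (not isolated)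
Conditions: (CF3CO)2O, pyridine, CH2Cl2, −20 °C; evaporate; (CF3)2CHOH (0.01 M), 0 to 23 °C
Reagents that add atoms: none
Why: Proposed new method: trifluoroacetylation turns the tertiary hydroxyl into a leaving group (19), which ionises in the strongly ionising and barely nucleophilic (CF3)2CHOH with backside participation of the neighbouring bromine, so that the bridged bromonium ion is regenerated with the CHBr configuration intact, and the linker-side enol of the ketone (20) attacks the CMe2 carbon anti to bromine to form the C2–C3 bond of ring A. The closest known reaction types are the stereospecific solvolysis of enantioenriched bromohydrin esters with capture of the bromonium ion by an alkene, the Lewis-acid cation–enol cyclisation of alkenyl β-keto esters, and the acid-induced O-to-C isomerisation in selenium-induced cyclisations of such keto esters; capture by the enol of an unactivated ketone is the untested extension. Ring A closes in a 6-(enolendo) mode that is endo at the three-membered bromonium ring, both carbons of which become ring members. C4 keeps its R configuration, and the new centre C2 (R) is set kinetically by a chair transition state in which the C–Br bond lies anti to the forming bond and is therefore equatorial while the (Z)-enol puts the linker equatorial, cis to bromine; because an axial bromine costs little in a 4-bromocyclohexanone the equilibrium preference for this epimer should be small, so the reaction is stopped once 19 is consumed instead of relying on epimerisation. The step needs carbon capture by the correct enol: the enol on the other side could only close a four-membered ring, and capture by the carbonyl oxygen merely rebuilds a tertiary, bromine-assisted C–O bond that ionises again, so that only the irreversible C–C closure drains the system. High dilution, low temperature, the pyridinium trifluoroacetate buffer and the absence of any electron-rich alkene are meant to spare the tertiary allylic ether of ring B and to shut down bromine transfer between molecules.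

**Step 14**
Reactants: 21 ring A bromoketone
Product: 22 (1S,2R,4R)-4-bromo-2-{2-[(2S,3R,6S)-3-bromo-6-ethenyl-2,6-dimethyloxan-2-yl]ethyl}-1,3,3-trimethylcyclohexan-1-ol (target)
Conditions: MeLi, CeCl3, THF, −78 °C; then 21, −78 °C; H2O
Reagents that add atoms: methyllithium (delivered as MeCeCl2), C[Li]
Why: In this organocerium 1,2-addition the weakly basic MeCeCl2 adds without enolising the ketone or displacing either bromide, and it arrives on the equatorial trajectory because the axial methyl on C3 blocks the axial one, so the new methyl is equatorial and the C1 hydroxyl axial, cis to the linker (1S).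

**Compound list**
1 | (3S,6E)-nerolidol | C=C[C@](O)(C)CC/C=C(C)/CCC=C(C)C | starting material
2 | (3S,6E)-10-bromo-3,7,11-trimethyldodeca-1,6-diene-3,11-diol (C10 epimers) | C=C[C@](O)(C)CC/C=C(C)/CCC(Br)C(C)(C)O | intermediate
3 | (3S,6E)-10,11-epoxy-3,7,11-trimethyldodeca-1,6-dien-3-ol (C10 epimers) | C=C[C@](O)(C)CC/C=C(C)/CCC1OC1(C)C | intermediate
4 | (3S,6E)-3,7,11-trimethyldodeca-1,6-diene-3,10,11-triol (not isolated) | C=C[C@](O)(C)CC/C=C(C)/CCC(O)C(C)(C)O | intermediate
5 | (4E,8S)-8-hydroxy-4,8-dimethyldeca-4,9-dienal | C=C[C@](O)(C)CC/C=C(C)/CCC=O | intermediate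
6 | (4E,8S)-4,8-dimethyldeca-4,9-diene-1,8-diol | C=C[C@](O)(C)CC/C=C(C)/CCCO | intermediate
7 | (3S,6E)-10-iodo-3,7-dimethyldeca-1,6-dien-3-ol | C=C[C@](O)(C)CC/C=C(C)/CCCI | intermediate
8 | (3S,6E)-3,7-dimethyl-10-(phenylsulfonyl)deca-1,6-dien-3-ol | C=C[C@](O)(C)CC/C=C(C)/CCCS(=O)(=O)c1ccccc1 | intermediate
9 | (2S,3R,6S)-3-bromo-6-ethenyl-2,6-dimethyl-2-[3-(phenylsulfonyl)propyl]oxane | C=C[C@]1(C)CC[C@@H](Br)[C@](C)(CCCS(=O)(=O)c2ccccc2)O1 | intermediate
10 | 5-methylhex-4-enoic acid | CC(C)=CCCC(=O)O | starting material
11 | 1-(imidazol-1-yl)-5-methylhex-4-en-1-one (not isolated) | CC(C)=CCCC(=O)n1ccnc1 | intermediate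
12 | N-methoxy-N,5-dimethylhex-4-enamide | CC(C)=CCCC(=O)N(C)OC | intermediate
13 | 3-[(2S)-3,3-dimethyloxiran-2-yl]-N-methoxy-N-methylpropanamide | CON(C)C(=O)CC[C@@H]1OC1(C)C | intermediate
14 | α-lithiated sulfone from 9 (not isolated) | C=C[C@]1(C)CC[C@@H](Br)[C@](C)(CCC([Li])S(=O)(=O)c2ccccc2)O1 | intermediate
15 | lithium alkoxide adduct of 14 to 13 (not isolated) | C=C[C@]1(C)CC[C@@H](Br)[C@](C)(CCC(S(=O)(=O)c2ccccc2)C(O[Li])(N(C)OC)CC[C@@H]2OC2(C)C)O1 | intermediate
16 | β-keto sulfone (epimers at the sulfone carbon) | C=C[C@]1(C)CC[C@@H](Br)[C@](C)(CCC(S(=O)(=O)c2ccccc2)C(=O)CC[C@@H]2OC2(C)C)O1 | intermediate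
17 | keto epoxide | C=C[C@]1(C)CC[C@@H](Br)[C@](C)(CCCC(=O)CC[C@@H]2OC2(C)C)O1 | intermediate
18 | keto bromohydrin (key-step precursor) | C=C[C@]1(C)CC[C@@H](Br)[C@](C)(CCCC(=O)CC[C@@H](Br)C(C)(C)O)O1 | intermediate
19 | tertiary trifluoroacetate of 18 (not isolated) | C=C[C@]1(C)CC[C@@H](Br)[C@](C)(CCCC(=O)CC[C@@H](Br)C(C)(C)OC(=O)C(F)(F)F)O1 | intermediate
20 | bromonium ion in its linker-side (Z)-enol form, trifluoroacetate salt (not isolated) | C=C[C@]1(C)CC[C@@H](Br)[C@](C)(CC/C=C(\O)CC[C@H]2[Br+]C2(C)C)O1.[O-]C(=O)C(F)(F)F | intermediate
21 | ring A bromoketone (key-step product) | C=C[C@]1(C)CC[C@@H](Br)[C@](C)(CC[C@@H]2C(C)(C)[C@H](Br)CCC2=O)O1 | intermediate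
22 | CNP0244533.1 | C=C[C@]1(C)CC[C@@H](Br)[C@](C)(CC[C@@H]2C(C)(C)[C@H](Br)CC[C@]2(C)O)O1 | target

**Step count**
Total steps: 14. Longest linear sequence: 12 (steps 1–7 and 10–14).

**Steps most likely to fail**

1. Step 13.
- What may go wrong: enolisation is the slow event, so the ion may be lost first. Possible paths are proton loss from the tertiary cation, oxygen capture that does not revert, and bromine transfer to the enol carbon. The allylic ether of ring B may also ionise.
- Fallback (known chemistry): Lewis-acid α-tert-alkylation of a preformed silyl enol ether by an SN1-active tertiary ester in an aprotic solvent. It sets out from 19, made from 18 as in step 13 and kept in CH2Cl2.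
- TMSOTf and Et3N at 0 °C should give the linker-side (Z)-trimethylsilyl enol ether F1 beside the regioisomeric (Z)-trimethylsilyl enol ether F2.
- TiCl4 in CH2Cl2 at −78 °C then ionises the trifluoroacetate. F1 closes through the same chair to 21, where the route is rejoined.
- F2 cannot form a six-membered carbocycle and is lost, which is the price of this variant.

2. Step 7.
- What may go wrong: poor facial selectivity, because the controlling centre carries two groups of similar size, and some 5-exo closure.
- Fallback (reagent control): the bromonium ion is made by ionisation and not by bromination. It sets out from 8.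
- TESOTf and 2,6-lutidine give the triethylsilyl ether F3.
- Shi epoxidation with the same L-fructose-derived ketone gives the (6S,7S)-epoxide F4.
- Li2NiBr4 opens it at the secondary carbon with inversion to the (6R,7S)-bromohydrin F5.
- (CF3CO)2O and pyridine give the tertiary trifluoroacetate F6.
- In (CF3)2CHOH this ionises with bromine participation, and the silyl ether oxygen attacks the tertiary carbon anti to bromine (net retention there). The silyl group leaves, and the route is rejoined at 9 as one diastereomer.

3. Step 12.
- What may go wrong: bromide attack at the tertiary carbon, or participation of the ketone oxygen in the activated epoxide.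
- Fallback: the bromide is set on fragment 2 before the union, where no ketone is present and regioisomers are removed on a small molecule. It sets out from 13.
- Li2NiBr4 gives the (4R)-bromohydrin amide F7, and catalytic TsOH in CH2Cl2 closes it to the δ-lactone F8.
- Addition of F8 to 14 (from 9 as in step 10) at −78 °C and an AcOH quench should give the β-keto sulfone bromohydrin F9. The tertiary alkoxide released on ring opening is at once protonated by the acidic β-keto sulfone and cannot reclose the epoxide.
- SmI2 as in step 11 then leads to 18, where the route is rejoined.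

**Further compounds**
F1 | step 13 | linker-side (Z)-trimethylsilyl enol ether of 19 | C=C[C@]1(C)CC[C@@H](Br)[C@](C)(CC/C=C(\O[Si](C)(C)C)CC[C@@H](Br)C(C)(C)OC(=O)C(F)(F)F)O1
F2 | step 13 | regioisomeric (Z)-trimethylsilyl enol ether of 19 | C=C[C@]1(C)CC[C@@H](Br)[C@](C)(CCC/C(O[Si](C)(C)C)=C/C[C@@H](Br)C(C)(C)OC(=O)C(F)(F)F)O1
F3 | step 7 | (3S,6E)-3,7-dimethyl-10-(phenylsulfonyl)-3-(triethylsilyloxy)deca-1,6-diene | C=C[C@](O[Si](CC)(CC)CC)(C)CC/C=C(C)/CCCS(=O)(=O)c1ccccc1
F4 | step 7 | (3S,6S,7S)-6,7-epoxide of F3 | C=C[C@](O[Si](CC)(CC)CC)(C)CC[C@@H]1O[C@@]1(C)CCCS(=O)(=O)c1ccccc1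
F5 | step 7 | (3S,6R,7S)-6-bromo-3,7-dimethyl-10-(phenylsulfonyl)-3-(triethylsilyloxy)dec-1-en-7-ol | C=C[C@](O[Si](CC)(CC)CC)(C)CC[C@@H](Br)[C@](C)(CCCS(=O)(=O)c1ccccc1)O
F6 | step 7 | tertiary trifluoroacetate of F5 | C=C[C@](O[Si](CC)(CC)CC)(C)CC[C@@H](Br)[C@](C)(CCCS(=O)(=O)c1ccccc1)OC(=O)C(F)(F)F
F7 | step 12 | (4R)-4-bromo-5-hydroxy-N-methoxy-N,5-dimethylhexanamide | CON(C)C(=O)CC[C@@H](Br)C(C)(C)O
F8 | step 12 | (5R)-5-bromo-6,6-dimethyloxan-2-one | O=C1CC[C@@H](Br)C(C)(C)O1
F9 | step 12 | β-keto sulfone bromohydrin (epimers at the sulfone carbon) | C=C[C@]1(C)CC[C@@H](Br)[C@](C)(CCC(S(=O)(=O)c2ccccc2)C(=O)CC[C@@H](Br)C(C)(C)O)O1
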